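Labels: indole N1, C2, C3, C3a, C4–C7, C7a; pyrimidine N1', C2' (Br), N3', C4' (NH2), C5' (bonded to C3), C6'.
Cuts, in order: O–H back to O–Me; C4'–N back to C4'–Br; both C'–Br bonds back to a uracil; N1'–C6', N3'–C4' and C5'–C6' (urea, a one-carbon aminal, an indole-3-acetate); then C3–C3a; last N1–C2.
Enabling feature: C3a sits between C7a (bearing N1) and C4 (bearing O). The only other carbon ortho to N1, C7, is filled by Br, so a ketone hung on N1 through C2 can reach only the ether-activated C3a of the benzene ring.
Forward order: the benzene ring is purchased, the pyrrole ring closes in step 3, the pyrimidine ring closes in step 5, and bromine, nitrogen and the phenol are adjusted afterwards.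
Stereochemistry: the target has no stereocentre and no stereogenic double bond, so nothing has to be controlled.

Key step: step 3

Remark: the 1H-indole/4'-amino tautomer drawn is taken as the target. The alkene geometries of 7 and 8 are assigned by analogy and disappear in step 5.

Step 1
Reactants: 1 2-bromo-5-methoxyaniline
Product: 2 N-(2-bromo-5-methoxyphenyl)methanesulfonamide
Conditions: MeSO2Cl (1.1 equiv), pyridine, CH2Cl2, 0 °C to rt
Reagents that add atoms: methanesulfonyl chloride, CS(=O)(=O)Cl
Why: N-sulfonylation of an aniline with a sulfonyl chloride in pyridine is routine, and the weak base together with the ortho bromine should hold the reaction at the mono-sulfonamide.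

Step 2
Reactants: 2 N-(2-bromo-5-methoxyphenyl)methanesulfonamide; 3 ethyl 4-chloro-3-oxobutanoate
Product: 4 ethyl 4-[N-(2-bromo-5-methoxyphenyl)methanesulfonamido]-3-oxobutanoate
Conditions: K2CO3 (1.2 equiv), DMF, 0 °C to rt, 3 added slowly
Reagents that add atoms: none
Why: This is an SN2 N-alkylation of a sulfonamide anion by an alpha-chloro ketone, in which the N-aryl sulfonamide N–H is more acidic than the C2 methylene of 3, so a small excess of mild base and slow addition should keep the nucleophile ionised and the electrophile largely un-enolised.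

Step 3
Reactants: 4 ethyl 4-[N-(2-bromo-5-methoxyphenyl)methanesulfonamido]-3-oxobutanoate
Product: 6 ethyl 2-[7-bromo-1-(methanesulfonyl)-4-methoxy-1H-indol-3-yl]acetate, via 3-hydroxyindoline 5 (not isolated)
Conditions: P2O5 in MeSO3H (1:10 w/w), rt to 45 °C; poured on ice
Reagents that add atoms: none
Why: The strong acid protonates the ketone oxygen of 4, the arene carbon between the N-bearing and OMe-bearing carbons (future C3a) adds to the carbonyl carbon (future C3) to give the tertiary benzylic alcohol 5 after rearomatisation, and 5 ionises and loses a proton from C2 to furnish the aromatic pyrrole ring while P2O5 binds the water; an exocyclic alkylidene-acetate isomer, should it form, would be funnelled to the indole by the same acid. The closest known reaction types are the acid cyclodehydration of N-acyl or N-sulfonyl alpha-anilino ketones to 3-substituted indoles (a Bischler-type closure without the amine exchange) and the conversion of 4-aryloxyacetoacetates into benzofuran-3-acetates, both intramolecular Friedel-Crafts hydroxyalkylations followed by dehydration. The one ring formed (N1, C2, C3, C3a, C7a) closes in the 5-exo-trig mode, the C=O bond lying outside the new ring. No stereocentre survives, because the carbinol carbon of 5 arises as a racemate and becomes sp2 on dehydration. Regioselectivity is needed between the two carbons ortho to nitrogen and is fixed by the substrate, since one carries bromine, the other is activated by the adjacent methoxy group, and every other ring carbon is out of reach of the short N–CH2–C tether. Chemoselectivity rests on the sulfonyl group, which keeps nitrogen unprotonated and immobile so that no 1,2-shift to a 2-substituted indole occurs, and on the ketone being far more electrophilic than the ester in this medium; the small mesyl group also fits beside the C7 bromine and offers no second arene to the cation.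

Step 4
Reactants: 6 ethyl 2-[7-bromo-1-(methanesulfonyl)-4-methoxy-1H-indol-3-yl]acetate
Product: 7 ethyl (2E)-2-[7-bromo-1-(methanesulfonyl)-4-methoxy-1H-indol-3-yl]-3-(dimethylamino)prop-2-enoate
Conditions: t-BuOCH(NMe2)2 (2 equiv), toluene, 95 °C
Reagents that add atoms: tert-butoxybis(dimethylamino)methane (Bredereck's reagent), CC(C)(C)OC(N(C)C)N(C)C
Why: Aminomethylenation of an arylacetate CH2 with Bredereck's reagent is a formylation equivalent known for indole-3-acetates that needs no added alkoxide, so the N-mesyl group should be spared, and it installs C6' at the correct oxidation level.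

Step 5
Reactants: 7 ethyl (2E)-2-[7-bromo-1-(methanesulfonyl)-4-methoxy-1H-indol-3-yl]-3-(dimethylamino)prop-2-enoate
Product: 9 5-(7-bromo-4-methoxy-1H-indol-3-yl)pyrimidine-2,4(1H,3H)-dione, via ureidoacrylate 8 (not isolated)
Conditions: urea (3 equiv), 37% HCl (1.5 equiv), EtOH, reflux; then KOH (8 equiv), EtOH–H2O, reflux; HCl to pH 5
Reagents that add atoms: urea, NC(N)=O
Why: Acid-catalysed transamination of the push-pull enamine by urea followed by base-induced ring closure of the terminal NH2 onto the ester is the classical [3+3] uracil synthesis, precedented on 2-(indol-3-yl)-3-(dimethylamino)acrylates, and hot aqueous-ethanolic KOH should hydrolyse the N-sulfonylindole in the same operation.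

Step 6
Reactants: 9 5-(7-bromo-4-methoxy-1H-indol-3-yl)pyrimidine-2,4(1H,3H)-dione
Product: 10 7-bromo-3-(2,4-dibromopyrimidin-5-yl)-4-methoxy-1H-indole
Conditions: POBr3 (5 equiv), PhNMe2 (2 equiv), toluene, 105 °C; ice/aq. NaHCO3
Reagents that add atoms: phosphorus oxybromide, O=P(Br)(Br)Br
Why: Deoxybromination of a uracil through its O-phosphorylated lactim forms is the standard entry to 2,4-dibromopyrimidines, the absence of DMF excludes Vilsmeier formylation of the indole, and PhNMe2 buffers HBr so that the methyl ether should persist.

Step 7
Reactants: 10 7-bromo-3-(2,4-dibromopyrimidin-5-yl)-4-methoxy-1H-indole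
Product: 11 2-bromo-5-(7-bromo-4-methoxy-1H-indol-3-yl)pyrimidin-4-amine
Conditions: NH3 (2 M in i-PrOH, excess), THF, sealed tube, rt to 45 °C
Reagents that add atoms: ammonia, N
Why: In the SNAr reaction of 2,4-dihalopyrimidines C4' is attacked first (larger LUMO coefficient, para-quinoid Meisenheimer adduct), the small nucleophile tolerates the neighbouring indolyl group, and the new amino group deactivates the ring so that C2'–Br should remain.

Step 8
Reactants: 11 2-bromo-5-(7-bromo-4-methoxy-1H-indol-3-yl)pyrimidin-4-amine
Product: 12 3-(4-amino-2-bromopyrimidin-5-yl)-7-bromo-1H-indol-4-ol (CNP0304210.0)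
Conditions: BBr3 (6 equiv), CH2Cl2, −78 °C to rt; ice-water, NaHCO3 to pH 7
Reagents that add atoms: none
Why: In this Lewis-acid cleavage of an aryl methyl ether with BBr3, the excess reagent saturates the basic nitrogens, any halide exchange at C2' is degenerate because both partners are bromide, and the aryl C–Br bond is inert.

Compound list
1 | 2-bromo-5-methoxyaniline | Nc1cc(OC)ccc1Br | starting material
2 | N-(2-bromo-5-methoxyphenyl)methanesulfonamide | CS(=O)(=O)Nc1cc(OC)ccc1Br | intermediate
3 | ethyl 4-chloro-3-oxobutanoate | CCOC(=O)CC(=O)CCl | starting material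
4 | ethyl 4-[N-(2-bromo-5-methoxyphenyl)methanesulfonamido]-3-oxobutanoate | CCOC(=O)CC(=O)CN(c1cc(OC)ccc1Br)S(C)(=O)=O | intermediate
5 | ethyl 2-[7-bromo-3-hydroxy-1-(methanesulfonyl)-4-methoxy-2,3-dihydro-1H-indol-3-yl]acetate (racemic, not isolated) | CCOC(=O)CC1(O)CN(S(C)(=O)=O)c2c(Br)ccc(OC)c12 | intermediate
6 | ethyl 2-[7-bromo-1-(methanesulfonyl)-4-methoxy-1H-indol-3-yl]acetate | CCOC(=O)Cc1cn(S(C)(=O)=O)c2c(Br)ccc(OC)c12 | intermediate
7 | ethyl (2E)-2-[7-bromo-1-(methanesulfonyl)-4-methoxy-1H-indol-3-yl]-3-(dimethylamino)prop-2-enoate | CCOC(=O)/C(=C/N(C)C)c1cn(S(C)(=O)=O)c2c(Br)ccc(OC)c12 | intermediate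
8 | ethyl (2Z)-2-[7-bromo-1-(methanesulfonyl)-4-methoxy-1H-indol-3-yl]-3-(carbamoylamino)prop-2-enoate (not isolated) | CCOC(=O)/C(=C\NC(N)=O)c1cn(S(C)(=O)=O)c2c(Br)ccc(OC)c12 | intermediate
9 | 5-(7-bromo-4-methoxy-1H-indol-3-yl)pyrimidine-2,4(1H,3H)-dione | O=c1[nH]cc(-c2c[nH]c3c(Br)ccc(OC)c23)c(=O)[nH]1 | intermediate
10 | 7-bromo-3-(2,4-dibromopyrimidin-5-yl)-4-methoxy-1H-indole | Brc1ncc(-c2c[nH]c3c(Br)ccc(OC)c23)c(Br)n1 | intermediate
11 | 2-bromo-5-(7-bromo-4-methoxy-1H-indol-3-yl)pyrimidin-4-amine | Nc1nc(Br)ncc1-c1c[nH]c2c(Br)ccc(OC)c12 | intermediate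
12 | 3-(4-amino-2-bromopyrimidin-5-yl)-7-bromo-1H-indol-4-ol | Nc1nc(Br)ncc1-c1c[nH]c2c(Br)ccc(O)c12 | target

Total step count: 8. Longest linear sequence: 8 steps (from 1).

Steps most likely to fail

Step 3. The cation may attack the bromine-bearing carbon, which is para to the methoxy group and electronically the better nucleophile, with loss or migration of bromine. Closure at a carbon flanked on both sides may also be slow enough for acid-promoted self-condensation of the keto ester to compete. The fallback forms C3–C3a by the [3,3]-sigmatropic shift of a Fischer indole synthesis instead of by electrophilic substitution, and it sets out from 1. Diazotisation (NaNO2, aq. HCl, 0 °C) gives 2-bromo-5-methoxybenzenediazonium chloride F1. SnCl2 in HCl reduces it to (2-bromo-5-methoxyphenyl)hydrazine F2, handled as its hydrochloride. Condensation with commercial ethyl 4-oxobutanoate in EtOH gives ethyl (4E)-4-[2-(2-bromo-5-methoxyphenyl)hydrazinylidene]butanoate F3. Heating in ethanolic HCl then rearranges this through the only free ortho carbon to ethyl 2-(7-bromo-4-methoxy-1H-indol-3-yl)acetate F4. N-Mesylation (NaH, MeSO2Cl, THF, 0 °C) comes back to the route at 6, so the later steps stay as written.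

Step 2. Proton transfer from the acidic methylene of the chloro keto ester to the base or to the sulfonamide anion may lead to self-condensation of the electrophile. N-alkylation of a nucleophile already hindered by the ortho bromine would then stall. The fallback removes the acidic methylene by masking the ketone as an enol ether, and it sets out from 2. Alkylation with commercial ethyl (E)-4-bromo-3-ethoxybut-2-enoate (K2CO3, DMF, rt), an allylic bromide, gives ethyl (E)-4-[N-(2-bromo-5-methoxyphenyl)methanesulfonamido]-3-ethoxybut-2-enoate F5. Mild hydrolysis of the enol ether (2 M HCl, THF, 40 °C) comes back to the route at 4.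

Step 6. Hot POBr3/HBr may cleave the methyl ether and phosphorylate the freed phenol. Adventitious bromination of the unprotected, electron-rich indole and incomplete replacement of the second oxygen are further risks. The fallback uses chlorine as a placeholder halogen and installs bromine last by halogen exchange, and it sets out from 9. POCl3/PhNMe2 at 100 °C gives 7-bromo-3-(2,4-dichloropyrimidin-5-yl)-4-methoxy-1H-indole F6. NH3 in i-PrOH/THF substitutes C4' to give 5-(7-bromo-4-methoxy-1H-indol-3-yl)-2-chloropyrimidin-4-amine F7. Heating with excess Me3SiBr in EtCN exchanges the activated C2' chloride for bromide through the N-silylpyrimidinium salt and comes back to the route at 11.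

Further compounds
F1 | step 3 | 2-bromo-5-methoxybenzenediazonium chloride | COc1ccc(Br)c(c1)[N+]#N.[Cl-]
F2 | step 3 | (2-bromo-5-methoxyphenyl)hydrazine | NNc1cc(OC)ccc1Br
F3 | step 3 | ethyl (4E)-4-[2-(2-bromo-5-methoxyphenyl)hydrazinylidene]butanoate | CCOC(=O)CC/C=N/Nc1cc(OC)ccc1Br
F4 | step 3 | ethyl 2-(7-bromo-4-methoxy-1H-indol-3-yl)acetate | CCOC(=O)Cc1c[nH]c2c(Br)ccc(OC)c12
F5 | step 2 | ethyl (E)-4-[N-(2-bromo-5-methoxyphenyl)methanesulfonamido]-3-ethoxybut-2-enoate | CCO/C(CN(c1cc(OC)ccc1Br)S(C)(=O)=O)=C/C(=O)OCC
F6 | step 6 | 7-bromo-3-(2,4-dichloropyrimidin-5-yl)-4-methoxy-1H-indole | COc1ccc(Br)c2[nH]cc(-c3cnc(Cl)nc3Cl)c12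
F7 | step 6 | 5-(7-bromo-4-methoxy-1H-indol-3-yl)-2-chloropyrimidin-4-amine | COc1ccc(Br)c2[nH]cc(-c3cnc(Cl)nc3N)c12
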